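| flask | substrate | capture agent | free catalyst | impurity | remark | time |
|---|---|---|---|---|---|---|
| alpha | 0.47 M | 0.0235 M | 2.3 mM | 0.32 mM | run made earlier |  |
| beta | 0.47 M | 0.0235 M | 2.3 mM | 0.64 mM | run made earlier |  |
| gamma | 0.47 M | 0.0235 M | 2.3 mM | 2.2 mM | run made earlier |  |
| Sunday's | 0.47 M | 0.0235 M | 2.3 mM | 0.25 mM |  | 6.0 h |
| Friday's | 0.47 M | 0.0235 M | 2.3 mM | 0.80 mM |  | 6.0 h |
| Wednesday's | 0.47 M | 0.0235 M | 2.3 mM | 2.0 mM |  | 6.0 h |

| run | time / h | product / % | substrate / % |
|---|---|---|---|
| alpha | 0.833 | 1.9 | 95.3 |
| alpha | 1.50 | 1.9 | 89.9 |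
| alpha | 2.50 | 4.3 | 81.3 |
| alpha | 3.00 | 7.8 | 80.3 |
| alpha | 4.00 | 12.4 | 74.2 |
| beta | 0.417 | 0.4 | 95.5 |
| beta | 1.00 | 0 | 93.5 |
| beta | 2.00 | 2.0 | 86.3 |
| beta | 3.00 | 5.6 | 80.5 |
| beta | 4.00 | 9.6 | 73.1 |
| gamma | 0.333 | 0 | 96.4 |
| gamma | 0.667 | 0 | 96.9 |
| gamma | 1.33 | 0.8 | 88.7 |
| gamma | 2.00 | 0 | 87.8 |
| gamma | 4.00 | 2.0 | 72.9 |

(each reading ± 1 percentage point)

- the numbers in the tables scatter with a standard deviation of 1 percentage point
- a reading or a percentage of product counts all its forms, free or not
- "hardly changes" means that all values lie within two and a half points (for a concentration: within two and a half percent of the largest)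

1. amount of product at the end, in percent of the substrate charged for Sunday's, Friday's, Wednesday's, in this order
2. the shape of the row from first to last (rises all the way / falls, then rises / hardly changes / falls all the way / rises, then falls)

- Start from what a closed flask cannot change: every part of the substrate charged stands as substrate, as product, or in a pool that no reading shows, so the pool is one minus the two readings.
- Read alpha, beta and gamma at 4.00 h: substrate stands at 74.2%, 73.1% and 72.9%, a spread of 1.3 percentage points, while product falls from 12.4% to 9.6% to 2.0%. So look for the impurity's harm on the way out of the pool.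
- Take the first way, by counting: suppose each impurity removes one free catalyst for good, with impurity as the limiting reagent of that loss. Sunday's then keeps 89.1%, and this surviving share, one minus the impurity charge over the catalyst charge, stands at 86.1%, 72.2% and 4.35% in alpha, beta and gamma.
- Take the second way, by reading: divide the late rise of product by the mean pool and the elapsed time, which gives a pull on the pool. Alpha gives 0.388 h⁻¹, beta 0.262 h⁻¹ and gamma 0.0536 h⁻¹.
- Compare the two ways against alpha. For beta, as a ratio to alpha, the count gives 0.839 and the reading 0.675, a gap of 0.163 that rests on rises of 8.1 points and 7.6 points between readings that each scatter by 1 point. For gamma they part, 0.0505 against 0.138, but gamma's pull rests on a rise of 2 points between two readings that each scatter by 1 point. Trust the count there.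
- Reckon the row, as my own estimate, with pool filling and emptying as first-order steps. Substrate gives 0.0773 h⁻¹, and alpha and beta give a pull per surviving share of 0.407 h⁻¹. With shares of 89.1%, 65.2% and 13.0%, product at 6.0 h comes to 23.2%, 19.6% and 5.72%, falling all the way.
- The forecast, on the ground that “The second step is what the impurity hurts”, gives 21%, 17% and 6%, falls all the way, lower than mine for Sunday's and Friday's.
- The flask gives 19.3%, 16.4% and 5.26%, falls all the way, so my reckoning stands 3.9 points high on Sunday's and 0.46 points high on Wednesday's.

    substrate → open intermediate (k = 2.10 × 10⁻⁵ s⁻¹)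
    free catalyst + impurity → spent catalyst (k = 2.10 L mol⁻¹ s⁻¹)
    free catalyst + product ⇌ idle complex, settled at all times (K = 6.30 L mol⁻¹)
    free catalyst + open intermediate → free catalyst + product (k = 0.0490 L mol⁻¹ s⁻¹)
    open intermediate + capture agent → trapped intermediate (k = 3.10 × 10⁻⁵ L mol⁻¹ s⁻¹)

- On Sunday's, free catalyst meets impurity with a half-life of 0.37 h, the other concentrations held at their charge, which is far shorter than the 9.2 h of substrate making open intermediate. At 6.00 h, free catalyst and idle complex together hold 89.1% of the catalyst charge on Sunday's, against a surviving share of 89.1%, and on Wednesday's they hold 13.0%, against 13.0%.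

(Readings and results stem from a simulated flask on assumed constants.)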